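The cyclohexenone ring (C3a, C4–C7, C7a) is read as a masked 2-alkylcyclohexane-1,3-dione: its vinylogous ester O1–C7a=C3a–C4=O places C4 and C7a in a 1,5-relationship through C5–C6–C7. The key step is a Michael–Claisen annulation in which dimethyl malonate adds to the vinyl terminus C6 of an acyclic dihydroxy vinyl ketone (C6–C7) and the ketone α'-carbon C3a then closes onto the malonate carbonyl (C3a–C7a); decarboxylation and closure of O1 onto C7a follow in the same pot. The precursor is open-chain; both glycol units come from the two enantiomers of 5-oxotetrahydrofuran-2-carboxylic acid by Felkin-controlled additions, and the C5 hydroxyl is installed last.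

Key step: step 8

Remark on the chemistry: ring atoms are numbered as in 1-benzofuran (O1, C2, C3, C3a, C4–C7, C7a) and side-chain carbons C3' to C11' outward from C2 (C3' and C7' carry the methyl groups); dione 17 is assumed to cyclise through its secondary C2 hydroxyl (five-membered ring) and not through the tertiary C3' hydroxyl.

Step 1
Reactants: 1 (2R)-5-oxooxolane-2-carboxylic acid
Product: 3 (5R)-5-acetyloxolan-2-one, via acid chloride 2 (not isolated)
Conditions: (COCl)2, DMF (cat.), CH2Cl2, 0 °C to rt; then MeZnCl, Pd(PPh3)4 (cat.), THF, 0 °C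
Reagents that add atoms: oxalyl chloride ClC(=O)C(=O)Cl (chlorine of 2 only); methylzinc chloride C[Zn]Cl
Why: The acid chloride should undergo palladium-catalysed Negishi acylation with the methylzinc reagent much faster than the lactone carbonyl reacts, and the neutral conditions leave the C6' stereocentre (taken from the starting acid) untouched.

Step 2
Reactants: 3 (5R)-5-acetyloxolan-2-one; 4 5-bromo-2-methylpent-2-ene
Product: 6 (5R)-5-[(2S)-2-hydroxy-6-methylhept-5-en-2-yl]oxolan-2-one, via Grignard reagent 5 (not isolated)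
Conditions: 4, Mg, THF, rt; then 3, THF, −78 °C; aq. NH4Cl
Reagents that add atoms: magnesium [Mg] (magnesium of 5 only)
Why: Grignard 1,2-addition to the ketone (far more electrophilic than the lactone at −78 °C) should follow the polar Felkin–Anh (Cornforth) model, the lactone C6'–O bond lying anti to the incoming homoprenyl group, which passes the C6' hydrogen and so sets C7' as S (6'R,7'S, anti glycol).

Step 3
Reactants: 6 (5R)-5-[(2S)-2-hydroxy-6-methylhept-5-en-2-yl]oxolan-2-one
Product: 7 prop-2-en-1-yl 3-[(4R,5S)-2,2,5-trimethyl-5-(4-methylpent-3-en-1-yl)-1,3-dioxolan-4-yl]propanoate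
Conditions: allyl alcohol (solvent), 2-methoxypropene, TsOH (cat.), 40 °C
Reagents that add atoms: allyl alcohol C=CCO; 2-methoxypropene COC(C)=C
Why: Acid-catalysed alcoholysis of the γ-lactone (Fischer-type transesterification) should be pulled to the open allyl ester because the liberated secondary/tertiary 1,2-diol is trapped at once as its acetonide, and no stereocentre is touched.

Step 4
Reactants: 7 prop-2-en-1-yl 3-[(4R,5S)-2,2,5-trimethyl-5-(4-methylpent-3-en-1-yl)-1,3-dioxolan-4-yl]propanoate; 8 (2S)-5-oxooxolane-2-carboxylic acid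
Product: 10 prop-2-en-1-yl 3-oxo-3-[(2S)-5-oxooxolan-2-yl]-2-{[(4R,5S)-2,2,5-trimethyl-5-(4-methylpent-3-en-1-yl)-1,3-dioxolan-4-yl]methyl}propanoate, via acid chloride 9 (not isolated)
Conditions: 8, (COCl)2, DMF (cat.), CH2Cl2, 0 °C to rt; separately 7, LiHMDS (2.1 equiv), THF, −78 °C; then 9, −78 °C; AcOH
Reagents that add atoms: oxalyl chloride ClC(=O)C(=O)Cl (chlorine of 9 only)
Why: Crossed Claisen condensation, in which the lithium enolate of allyl ester 7 is C-acylated by acid chloride 9 at −78 °C, the second equivalent of base storing the β-keto ester as its enolate so that C2 next to the new ketone is not epimerised, and the new centre at C4' is of no consequence because it is removed in step 5.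

Step 5
Reactants: 10 prop-2-en-1-yl 3-oxo-3-[(2S)-5-oxooxolan-2-yl]-2-{[(4R,5S)-2,2,5-trimethyl-5-(4-methylpent-3-en-1-yl)-1,3-dioxolan-4-yl]methyl}propanoate
Product: 11 (5S)-5-{3-[(4R,5S)-2,2,5-trimethyl-5-(4-methylpent-3-en-1-yl)-1,3-dioxolan-4-yl]propanoyl}oxolan-2-one
Conditions: Pd(PPh3)4 (cat.), morpholine, THF, rt
Reagents that add atoms: none
Why: Tsuji–Trost deallylation, in which palladium ionises the allyl ester, morpholine captures the π-allyl fragment and the β-keto acid loses CO2 at room temperature, neutral conditions that should leave the α-acyloxy ketone centre C2 and the acetonide intact.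

Step 6
Reactants: 11 (5S)-5-{3-[(4R,5S)-2,2,5-trimethyl-5-(4-methylpent-3-en-1-yl)-1,3-dioxolan-4-yl]propanoyl}oxolan-2-one
Product: 12 (5S)-5-{(2S)-2-hydroxy-4-[(4R,5S)-2,2,5-trimethyl-5-(4-methylpent-3-en-1-yl)-1,3-dioxolan-4-yl]butan-2-yl}oxolan-2-one
Conditions: MeTi(OiPr)3, THF, −40 to 0 °C
Reagents that add atoms: methyltitanium triisopropoxide C[Ti](OC(C)C)(OC(C)C)OC(C)C
Why: The non-chelating, ketone-selective organotitanium reagent should add to the ketone and not to the lactone, and polar Felkin–Anh control by the C2–O bond (methyl anti to O1, passing the C2 hydrogen) sets C3' as S (2S,3'S, syn glycol).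

Step 7
Reactants: 12 (5S)-5-{(2S)-2-hydroxy-4-[(4R,5S)-2,2,5-trimethyl-5-(4-methylpent-3-en-1-yl)-1,3-dioxolan-4-yl]butan-2-yl}oxolan-2-one
Product: 13 (6S,7S)-6,7-dihydroxy-7-methyl-9-[(4R,5S)-2,2,5-trimethyl-5-(4-methylpent-3-en-1-yl)-1,3-dioxolan-4-yl]non-1-en-3-one
Conditions: CH2=CHMgBr (2.2 equiv), THF, −78 °C; AcOH, −78 °C; used crude
Reagents that add atoms: vinylmagnesium bromide C=C[Mg]Br
Why: Mono-addition of the vinyl Grignard reagent to the γ-lactone should stop at the cyclic magnesium lactolate, which is stable at −78 °C and releases the hydroxy vinyl ketone (as its hemiketals) only on cold acidic quench, one equivalent of reagent being consumed by the tertiary hydroxyl and no stereocentre being touched.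

Step 8
Reactants: 13 (6S,7S)-6,7-dihydroxy-7-methyl-9-[(4R,5S)-2,2,5-trimethyl-5-(4-methylpent-3-en-1-yl)-1,3-dioxolan-4-yl]non-1-en-3-one
Product: 18 (2S)-2-{(2S)-2-hydroxy-4-[(4R,5S)-2,2,5-trimethyl-5-(4-methylpent-3-en-1-yl)-1,3-dioxolan-4-yl]butan-2-yl}-3,5,6,7-tetrahydro-1-benzofuran-4(2H)-one, via Michael adduct 14 (not isolated), via Claisen ester 15 (not isolated), via keto acid 16 (not isolated), via dione 17 (not isolated)
Conditions: CH2(CO2Me)2 (1.5 equiv), NaOMe (3 equiv), MeOH, 0 to 65 °C; then 2 M NaOH, 65 °C; AcOH to pH 4–5, 60 °C; then PPTS (cat.), PhMe, 60 °C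
Reagents that add atoms: dimethyl malonate COC(=O)CC(=O)OC; sodium hydroxide [Na+].[OH-] (oxygen of 16 only)
Why: Methoxide generates the malonate anion, which adds to C6 of the vinyl ketone (Michael addition, C6–C7); the δ-keto diester is then enolised at C3a and closes onto one ester carbonyl (intramolecular Claisen condensation, C3a–C7a), the sequence being driven by formation of the stabilised enolate of 15. The closest known reaction type is the Michael–Claisen (dimedone-type) synthesis of cyclohexane-1,3-diones from enones and malonates, followed in the same flask by the usual saponification and decarboxylation. The carbocycle closes by a 6-exo-trig acyl substitution, and the dihydrofuran ring closes afterwards by 5-exo-trig hemiketalisation of the C2 hydroxyl on C7a and acid-catalysed dehydration to the conjugated enol ether. No permanent stereocentre is created: C2 and C3' are spectators, and the labile centres at C3a and C7 disappear on enolisation and decarboxylation. The step needs enolisation toward C3a (the only α-carbon that can form a six-membered ring, C5 giving a four-membered one) and ring closure by the secondary C2 hydroxyl instead of the tertiary C3' hydroxyl, which faster five-membered hemiketal formation at the less hindered oxygen should secure; the two carbonyls of dione 17 are constitutionally equivalent, so no regiochemical issue arises.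

Step 9
Reactants: 18 (2S)-2-{(2S)-2-hydroxy-4-[(4R,5S)-2,2,5-trimethyl-5-(4-methylpent-3-en-1-yl)-1,3-dioxolan-4-yl]butan-2-yl}-3,5,6,7-tetrahydro-1-benzofuran-4(2H)-one
Product: 19 (2S,5R)-5-hydroxy-2-{(2S)-2-hydroxy-4-[(4R,5S)-2,2,5-trimethyl-5-(4-methylpent-3-en-1-yl)-1,3-dioxolan-4-yl]butan-2-yl}-3,5,6,7-tetrahydro-1-benzofuran-4(2H)-one
Conditions: NaHMDS (2.2 equiv), THF, −78 °C; then (+)-(8,8-dichlorocamphorylsulfonyl)oxaziridine, −78 to −40 °C; AcOH
Reagents that add atoms: (+)-(8,8-dichlorocamphorylsulfonyl)oxaziridine CC1(C)[C@@H]2CC[C@]13CS(=O)(=O)N4O[C@@]34C2(Cl)Cl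
Why: Kinetic deprotonation of the vinylogous ester should occur at the α'-carbon C5 (the tertiary hydroxyl being held as its alkoxide), and electrophilic hydroxylation of the enolate by the enantiopure N-sulfonyloxaziridine (Davis-type oxidation) is reagent-controlled, the (+)-antipode being proposed to deliver oxygen to the Re face of C5 (5R) by analogy with cyclic aryl ketone enolates, since C2 is too remote to bias the flat bicycle.

Step 10
Reactants: 19 (2S,5R)-5-hydroxy-2-{(2S)-2-hydroxy-4-[(4R,5S)-2,2,5-trimethyl-5-(4-methylpent-3-en-1-yl)-1,3-dioxolan-4-yl]butan-2-yl}-3,5,6,7-tetrahydro-1-benzofuran-4(2H)-one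
Product: 20 (2S,5R)-5-hydroxy-2-[(2S,5R,6S)-2,5,6-trihydroxy-6,10-dimethylundec-9-en-2-yl]-3,5,6,7-tetrahydro-1-benzofuran-4(2H)-one
Conditions: AcOH/H2O (4:1), 45 °C
Reagents that add atoms: none
Why: Acid-catalysed hydrolysis of the acetonide should release the C6'/C7' glycol without touching the vinylogous ester, the α-hydroxy ketone or the trisubstituted alkene under these mild conditions.

Compound list
1 | (2R)-5-oxooxolane-2-carboxylic acid | OC(=O)[C@H]1CCC(=O)O1 | starting material
2 | (2R)-5-oxooxolane-2-carbonyl chloride | ClC(=O)[C@H]1CCC(=O)O1 | intermediate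
3 | (5R)-5-acetyloxolan-2-one | CC(=O)[C@H]1CCC(=O)O1 | intermediate
4 | 5-bromo-2-methylpent-2-ene | CC(C)=CCCBr | starting material
5 | (4-methylpent-3-en-1-yl)magnesium bromide | CC(C)=CCC[Mg]Br | intermediate
6 | (5R)-5-[(2S)-2-hydroxy-6-methylhept-5-en-2-yl]oxolan-2-one | CC(C)=CCC[C@](C)(O)[C@H]1CCC(=O)O1 | intermediate
7 | prop-2-en-1-yl 3-[(4R,5S)-2,2,5-trimethyl-5-(4-methylpent-3-en-1-yl)-1,3-dioxolan-4-yl]propanoate | CC(C)=CCC[C@]1(C)OC(C)(C)O[C@@H]1CCC(=O)OCC=C | intermediate
8 | (2S)-5-oxooxolane-2-carboxylic acid | OC(=O)[C@@H]1CCC(=O)O1 | starting material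
9 | (2S)-5-oxooxolane-2-carbonyl chloride | ClC(=O)[C@@H]1CCC(=O)O1 | intermediate
10 | prop-2-en-1-yl 3-oxo-3-[(2S)-5-oxooxolan-2-yl]-2-{[(4R,5S)-2,2,5-trimethyl-5-(4-methylpent-3-en-1-yl)-1,3-dioxolan-4-yl]methyl}propanoate (both epimers at the ester α-carbon) | CC(C)=CCC[C@]1(C)OC(C)(C)O[C@@H]1CC(C(=O)OCC=C)C(=O)[C@@H]1CCC(=O)O1 | intermediate
11 | (5S)-5-{3-[(4R,5S)-2,2,5-trimethyl-5-(4-methylpent-3-en-1-yl)-1,3-dioxolan-4-yl]propanoyl}oxolan-2-one | CC(C)=CCC[C@]1(C)OC(C)(C)O[C@@H]1CCC(=O)[C@@H]1CCC(=O)O1 | intermediate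
12 | (5S)-5-{(2S)-2-hydroxy-4-[(4R,5S)-2,2,5-trimethyl-5-(4-methylpent-3-en-1-yl)-1,3-dioxolan-4-yl]butan-2-yl}oxolan-2-one | CC(C)=CCC[C@]1(C)OC(C)(C)O[C@@H]1CC[C@](C)(O)[C@@H]1CCC(=O)O1 | intermediate
13 | (6S,7S)-6,7-dihydroxy-7-methyl-9-[(4R,5S)-2,2,5-trimethyl-5-(4-methylpent-3-en-1-yl)-1,3-dioxolan-4-yl]non-1-en-3-one (open form of its cyclic hemiketals) | CC(C)=CCC[C@]1(C)OC(C)(C)O[C@@H]1CC[C@](C)(O)[C@@H](O)CCC(=O)C=C | intermediate
14 | dimethyl 2-{(6S,7S)-6,7-dihydroxy-7-methyl-3-oxo-9-[(4R,5S)-2,2,5-trimethyl-5-(4-methylpent-3-en-1-yl)-1,3-dioxolan-4-yl]nonyl}propanedioate | CC(C)=CCC[C@]1(C)OC(C)(C)O[C@@H]1CC[C@](C)(O)[C@@H](O)CCC(=O)CCC(C(=O)OC)C(=O)OC | intermediate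
15 | methyl 3-{(2S,3S)-2,3-dihydroxy-3-methyl-5-[(4R,5S)-2,2,5-trimethyl-5-(4-methylpent-3-en-1-yl)-1,3-dioxolan-4-yl]pentyl}-2-hydroxy-4-oxocyclohex-2-ene-1-carboxylate (enol form; sodium salt in the flask) | CC(C)=CCC[C@]1(C)OC(C)(C)O[C@@H]1CC[C@](C)(O)[C@@H](O)CC1=C(O)C(C(=O)OC)CCC1=O | intermediate
16 | 3-{(2S,3S)-2,3-dihydroxy-3-methyl-5-[(4R,5S)-2,2,5-trimethyl-5-(4-methylpent-3-en-1-yl)-1,3-dioxolan-4-yl]pentyl}-2-hydroxy-4-oxocyclohex-2-ene-1-carboxylic acid | CC(C)=CCC[C@]1(C)OC(C)(C)O[C@@H]1CC[C@](C)(O)[C@@H](O)CC1=C(O)C(C(=O)O)CCC1=O | intermediate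
17 | 2-{(2S,3S)-2,3-dihydroxy-3-methyl-5-[(4R,5S)-2,2,5-trimethyl-5-(4-methylpent-3-en-1-yl)-1,3-dioxolan-4-yl]pentyl}-3-hydroxycyclohex-2-en-1-one (enol form of the cyclohexane-1,3-dione) | CC(C)=CCC[C@]1(C)OC(C)(C)O[C@@H]1CC[C@](C)(O)[C@@H](O)CC1=C(O)CCCC1=O | intermediate
18 | (2S)-2-{(2S)-2-hydroxy-4-[(4R,5S)-2,2,5-trimethyl-5-(4-methylpent-3-en-1-yl)-1,3-dioxolan-4-yl]butan-2-yl}-3,5,6,7-tetrahydro-1-benzofuran-4(2H)-one | CC(C)=CCC[C@]1(C)OC(C)(C)O[C@@H]1CC[C@](C)(O)[C@@H]1CC2=C(CCCC2=O)O1 | intermediate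
19 | (2S,5R)-5-hydroxy-2-{(2S)-2-hydroxy-4-[(4R,5S)-2,2,5-trimethyl-5-(4-methylpent-3-en-1-yl)-1,3-dioxolan-4-yl]butan-2-yl}-3,5,6,7-tetrahydro-1-benzofuran-4(2H)-one | CC(C)=CCC[C@]1(C)OC(C)(C)O[C@@H]1CC[C@](C)(O)[C@@H]1CC2=C(CC[C@@H](O)C2=O)O1 | intermediate
20 | (2S,5R)-5-hydroxy-2-[(2S,5R,6S)-2,5,6-trihydroxy-6,10-dimethylundec-9-en-2-yl]-3,5,6,7-tetrahydro-1-benzofuran-4(2H)-one | CC(C)=CCC[C@](C)(O)[C@H](O)CC[C@](C)(O)[C@@H]1CC2=C(CC[C@@H](O)C2=O)O1 | target

Total step count: 10 (the acid chloride 9 is prepared within step 4).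
Longest linear sequence: 10 steps, from 1 to 20.

Steps most likely to fail

Step 9. The oxygen transfer may show poor facial selectivity, because the enolate is flat, C2 is remote and the reagent is the only source of control; competing γ-deprotonation at C7 would also divert material. The fallback sets out from 18: α'-acetoxylation with Mn(OAc)3 (benzene, 80 °C) should give (2S)-2-{(2S)-2-hydroxy-4-[(4R,5S)-2,2,5-trimethyl-5-(4-methylpent-3-en-1-yl)-1,3-dioxolan-4-yl]butan-2-yl}-4-oxo-2,3,4,5,6,7-hexahydro-1-benzofuran-5-yl acetate F1 as both C5 epimers. A lipase that accepts only the (5R)-acetate (Candida antarctica lipase B, phosphate buffer/MTBE) would then release 19, where the route is rejoined; the untouched (5S)-acetate is re-equilibrated with DBU and resubmitted.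

Step 2. Felkin–Anh facial selectivity may be eroded by competing chelation through the lactone oxygen, and the methyl ketone may be enolised by the Grignard reagent. The fallback sets out from acid chloride 2: acylation of Grignard reagent 5 (Fe(acac)3 cat., THF, −78 °C) should give (5R)-5-(5-methylhex-4-enoyl)oxolan-2-one F2. LiOH (THF/H2O, 0 °C) opens the lactone to (4R)-4-hydroxy-9-methyl-5-oxodec-8-enoic acid F3 (as its lithium salt). Its magnesium α-alkoxide then directs MeMgBr by five-membered chelation, methyl entering anti to C5', to give (4R,5S)-4,5-dihydroxy-5,9-dimethyldec-8-enoic acid F4, which relactonises on acidification to 6.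

Step 7. The lactolate may collapse before the quench, so that a second equivalent of Grignard reagent adds to the liberated enone, and the free vinyl ketone may polymerise on work-up. The fallback sets out from 12: Me2AlCl and MeNHOMe·HCl (CH2Cl2, 0 °C) open the lactone to (4S,5S)-4,5-dihydroxy-N-methoxy-N,5-dimethyl-7-[(4R,5S)-2,2,5-trimethyl-5-(4-methylpent-3-en-1-yl)-1,3-dioxolan-4-yl]heptanamide F5. TMSCl/imidazole gives (4S,5S)-N-methoxy-N,5-dimethyl-7-[(4R,5S)-2,2,5-trimethyl-5-(4-methylpent-3-en-1-yl)-1,3-dioxolan-4-yl]-4,5-bis(trimethylsilyloxy)heptanamide F6. Vinylmagnesium bromide (THF, −78 to 0 °C) followed by aqueous citric acid should then give 13 directly, the chelated tetrahedral intermediate of the N-methoxy-N-methylamide preventing over-addition.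

Further compounds
F1 | step 9 | (2S)-2-{(2S)-2-hydroxy-4-[(4R,5S)-2,2,5-trimethyl-5-(4-methylpent-3-en-1-yl)-1,3-dioxolan-4-yl]butan-2-yl}-4-oxo-2,3,4,5,6,7-hexahydro-1-benzofuran-5-yl acetate (both C5 epimers) | CC(C)=CCC[C@]1(C)OC(C)(C)O[C@@H]1CC[C@](C)(O)[C@@H]1CC2=C(CCC(OC(C)=O)C2=O)O1
F2 | step 2 | (5R)-5-(5-methylhex-4-enoyl)oxolan-2-one | CC(C)=CCCC(=O)[C@H]1CCC(=O)O1
F3 | step 2 | (4R)-4-hydroxy-9-methyl-5-oxodec-8-enoic acid | CC(C)=CCCC(=O)[C@H](O)CCC(=O)O
F4 | step 2 | (4R,5S)-4,5-dihydroxy-5,9-dimethyldec-8-enoic acid | CC(C)=CCC[C@](C)(O)[C@H](O)CCC(=O)O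
F5 | step 7 | (4S,5S)-4,5-dihydroxy-N-methoxy-N,5-dimethyl-7-[(4R,5S)-2,2,5-trimethyl-5-(4-methylpent-3-en-1-yl)-1,3-dioxolan-4-yl]heptanamide | CC(C)=CCC[C@]1(C)OC(C)(C)O[C@@H]1CC[C@](C)(O)[C@@H](O)CCC(=O)N(C)OC
F6 | step 7 | (4S,5S)-N-methoxy-N,5-dimethyl-7-[(4R,5S)-2,2,5-trimethyl-5-(4-methylpent-3-en-1-yl)-1,3-dioxolan-4-yl]-4,5-bis(trimethylsilyloxy)heptanamide | CC(C)=CCC[C@]1(C)OC(C)(C)O[C@@H]1CC[C@](C)(O[Si](C)(C)C)[C@@H](O[Si](C)(C)C)CCC(=O)N(C)OC
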